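**Retrosynthetic overview**
- Feature: in the hydroxyindole, the oxygen on C5 is para to N1, C2 carries only hydrogen, and C3 carries the hexasubstituted central benzene ring. Cutting N1–C2 and C3–C3a therefore leads to a para-alkoxyphenylhydrazine and the arylacetaldehyde ArCH2CHO, where Ar is the central ring.
- The aldehyde is unmasked from a methyl enol ether made by Wittig homologation of 4-bromo-2,3,5,6-tetramethoxybenzaldehyde. This differentiated monobromide takes the 6-prenylindol-3-yl group in a single Suzuki–Miyaura coupling, so no statistical coupling of a dibromide is needed.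
- The indolylboronate comes from 6-bromoindole by N-silylation, Br–Li exchange with prenylation, and C3-selective C–H borylation.
- Ring order: the central benzene and the prenylindole bicycle are bought as rings. The only ring built is the pyrrole ring of the 5-oxygenated indole, closed in the penultimate step. The phenol travels as an allyl ether, which zerovalent palladium removes last.

Key step: step 11

Assumption: the methoxyvinyl intermediates are carried as E/Z mixtures and the hydrazone as whichever C=N isomer forms, because both geometries are erased later. The target has no stereocentre.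

**Step 1**
Reactants: 1 1,2,4,5-tetramethoxybenzene
Product: 2 1,4-dibromo-2,3,5,6-tetramethoxybenzene
Conditions: Br2 (2.1 equiv), CH2Cl2, 0 °C to rt
Reagents that add atoms: bromine, BrBr
Why: Electrophilic aromatic bromination, in which the only two free ring carbons are each flanked by two methoxy groups and lie para to one another, so double substitution can give only this dibromide.

**Step 2**
Reactants: 2 1,4-dibromo-2,3,5,6-tetramethoxybenzene
Product: 5 4-bromo-2,3,5,6-tetramethoxybenzaldehyde, via aryllithium 3 (not isolated), via lithium hemiaminal alkoxide 4 (not isolated)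
Conditions: n-BuLi (1.0 equiv), THF, −78 °C; DMF, −78 °C to 0 °C; 1 M aq HCl quench
Reagents that add atoms: N,N-dimethylformamide, CN(C)C=O
Why: Bromine–lithium exchange with one equivalent of n-BuLi should stop at the monolithio stage because a second exchange would place two carbanions on one ring, and formylation of the aryllithium with DMF gives a tetrahedral adduct that collapses to the aldehyde only on quench.

**Step 3**
Reactants: 5 4-bromo-2,3,5,6-tetramethoxybenzaldehyde
Product: 6 1-bromo-2,3,5,6-tetramethoxy-4-(2-methoxyethenyl)benzene (E/Z mixture)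
Conditions: Ph3P(CH2OMe)Cl, KOtBu, THF, 0 °C; then 5, 0 °C to rt
Reagents that add atoms: (methoxymethyl)triphenylphosphonium chloride, COC[P+](c1ccccc1)(c1ccccc1)c1ccccc1.[Cl-]
Why: Wittig methoxymethylenation, in which the small non-stabilised ylide adds readily even to a di-ortho-substituted, non-enolisable benzaldehyde and leaves the aryl bromide untouched.

**Step 4**
Reactants: 7 6-bromo-1H-indole
Product: 9 6-bromo-1-(triisopropylsilyl)-1H-indole, via sodium indolide 8 (not isolated)
Conditions: NaH, THF, 0 °C; TIPSCl, 0 °C to rt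
Reagents that add atoms: triisopropylsilyl chloride, CC(C)[Si](Cl)(C(C)C)C(C)C
Why: N-silylation of the indolide anion removes the acidic N–H and places a bulky group beside C2 and C7 that shields both positions in the next two steps.

**Step 5**
Reactants: 9 6-bromo-1-(triisopropylsilyl)-1H-indole
Product: 11 6-(3-methylbut-2-en-1-yl)-1-(triisopropylsilyl)-1H-indole, via 6-lithioindole 10 (not isolated)
Conditions: t-BuLi (2.0 equiv), THF, −78 °C; prenyl bromide, −78 °C to rt
Reagents that add atoms: prenyl bromide (1-bromo-3-methylbut-2-ene), CC(C)=CCBr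
Why: Bromine–lithium exchange followed by SN2 alkylation, in which the aryllithium attacks the unhindered primary carbon of prenyl bromide rather than the fully substituted alkene terminus, while the silyl group prevents deprotonation at C2.

**Step 6**
Reactants: 11 6-(3-methylbut-2-en-1-yl)-1-(triisopropylsilyl)-1H-indole
Product: 12 6-(3-methylbut-2-en-1-yl)-3-(4,4,5,5-tetramethyl-1,3,2-dioxaborolan-2-yl)-1-(triisopropylsilyl)-1H-indole
Conditions: [Ir(OMe)(cod)]2 (1.5 mol %), dtbpy (3 mol %), B2pin2 (1.0 equiv), hexane, 50 °C
Reagents that add atoms: bis(pinacolato)diboron, CC1(C)OB(OC1(C)C)B1OC(C)(C)C(C)(C)O1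
Why: Iridium-catalysed C–H borylation is sterically governed and is known to go to C3 of N-triisopropylsilylindoles; here C2 and C7 are blocked by silicon, C5 and C7 lie ortho to the prenyl group, C4 is peri-hindered, and no electrophilic halogen ever meets the alkene.

**Step 7**
Reactants: 6 1-bromo-2,3,5,6-tetramethoxy-4-(2-methoxyethenyl)benzene, 12 6-(3-methylbut-2-en-1-yl)-3-(4,4,5,5-tetramethyl-1,3,2-dioxaborolan-2-yl)-1-(triisopropylsilyl)-1H-indole
Product: 13 3-[2,3,5,6-tetramethoxy-4-(2-methoxyethenyl)phenyl]-6-(3-methylbut-2-en-1-yl)-1-(triisopropylsilyl)-1H-indole (E/Z mixture)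
Conditions: Pd(OAc)2 (5 mol %), SPhos (10 mol %), K3PO4, toluene/H2O, 90 °C
Reagents that add atoms: none
Why: Suzuki–Miyaura coupling, in which SPhos-ligated zerovalent palladium is a standard answer to electron-rich di-ortho-alkoxy aryl bromides, the enol ether and prenyl group are inert to the basic medium, and any silyl loss is made good in step 8.

**Step 8**
Reactants: 13 3-[2,3,5,6-tetramethoxy-4-(2-methoxyethenyl)phenyl]-6-(3-methylbut-2-en-1-yl)-1-(triisopropylsilyl)-1H-indole
Product: 14 3-[2,3,5,6-tetramethoxy-4-(2-methoxyethenyl)phenyl]-6-(3-methylbut-2-en-1-yl)-1H-indole (E/Z mixture)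
Conditions: TBAF (1.1 equiv), THF, 0 °C
Reagents that add atoms: none
Why: Fluoride-mediated N–Si cleavage is fast for N-silylindoles and is done at the base-stable enol ether stage, so that the enolisable aldehyde never meets basic fluoride.

**Step 9**
Reactants: 14 3-[2,3,5,6-tetramethoxy-4-(2-methoxyethenyl)phenyl]-6-(3-methylbut-2-en-1-yl)-1H-indole
Product: 15 2-{2,3,5,6-tetramethoxy-4-[6-(3-methylbut-2-en-1-yl)-1H-indol-3-yl]phenyl}acetaldehyde
Conditions: 1 M aq HCl/THF, dilute, rt, Ar; used without storage
Reagents that add atoms: water, O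
Why: Acid-catalysed enol ether hydrolysis (C-protonation, hydration of the oxocarbenium ion, loss of methanol) runs under far milder acid than protonation of the trisubstituted prenyl alkene, and both enol ether isomers give the same aldehyde.

**Step 10**
Reactants: 16 4-(allyloxy)aniline
Product: 19 [4-(allyloxy)phenyl]hydrazine, via diazonium chloride 17 (not isolated), via hydrazine hydrochloride 18 (not isolated)
Conditions: NaNO2, aq HCl, −5 to 0 °C; SnCl2·2H2O, conc. HCl, 0 °C; aq NaOH, Et2O extraction, used at once under Ar
Reagents that add atoms: sodium nitrite, [Na+].[O-]N=O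
Why: Diazotisation followed by stannous chloride reduction is the classical route from an aniline to an arylhydrazine, and the allyl aryl ether is inert to cold mineral acid and to divalent tin.

**Step 11**
Reactants: 15 2-{2,3,5,6-tetramethoxy-4-[6-(3-methylbut-2-en-1-yl)-1H-indol-3-yl]phenyl}acetaldehyde, 19 [4-(allyloxy)phenyl]hydrazine
Product: 21 5-(allyloxy)-3-{2,3,5,6-tetramethoxy-4-[6-(3-methylbut-2-en-1-yl)-1H-indol-3-yl]phenyl}-1H-indole, via hydrazone 20 (not isolated)
Conditions: EtOH, rt, Ar (hydrazone); evaporate; AcOH, 70 °C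
Reagents that add atoms: none
Why: This is a Fischer indole synthesis of a 3-arylindole from an arylacetaldehyde arylhydrazone, a long-established reaction class: condensation gives hydrazone 20, which in warm acetic acid tautomerises to the ene-hydrazine through its only enolisable carbon (the benzylic CH2) and, once N-protonated, undergoes the [3,3]-sigmatropic shift that breaks N–N and joins that carbon, already bearing the central ring, to an ortho carbon of the allyloxyphenyl ring (C3–C3a). Rearomatisation frees an aniline nitrogen that attacks the adjacent iminium carbon in a 5-exo-trig closure (N1–C2), and loss of NH3 from the aminal aromatises the new pyrrole ring. Regiochemistry needs no control, because the two ortho carbons of the para-substituted hydrazine are equivalent, so the oxygen must end at C5 and C2 must keep its hydrogen. The para-allyloxy donor speeds the rearrangement enough for a weak acid to suffice, which should spare the prenyl alkene and the allyl ether (whose aromatic Claisen rearrangement needs much higher temperature) and avoid the strong-acid 3-to-2 aryl migration of 3-arylindoles. Competing heterolytic N–N cleavage should be held back because the crowded central ring and its four methoxy groups are twisted out of conjugation and stabilise a cation at the ene-hydrazine carbon poorly. No stereocentre is formed.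

**Step 12**
Reactants: 21 5-(allyloxy)-3-{2,3,5,6-tetramethoxy-4-[6-(3-methylbut-2-en-1-yl)-1H-indol-3-yl]phenyl}-1H-indole
Product: 22 3-{2,3,5,6-tetramethoxy-4-[6-(3-methylbut-2-en-1-yl)-1H-indol-3-yl]phenyl}-1H-indol-5-ol (target)
Conditions: Pd(PPh3)4 (5 mol %), morpholine, THF, rt, Ar
Reagents that add atoms: none
Why: Tsuji–Trost-type deallylation, in which zerovalent palladium ionises the allyl aryl ether to a pi-allyl complex that morpholine intercepts, while the prenyl group has no leaving group and the four methyl ethers are untouched.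

**Compound list**
1 | 1,2,4,5-tetramethoxybenzene | COc1cc(OC)c(OC)cc1OC | starting material
2 | 1,4-dibromo-2,3,5,6-tetramethoxybenzene | COc1c(OC)c(Br)c(OC)c(OC)c1Br | intermediate
3 | (4-bromo-2,3,5,6-tetramethoxyphenyl)lithium | COc1c(OC)c(Br)c(OC)c(OC)c1[Li] | intermediate (not isolated)
4 | lithium (4-bromo-2,3,5,6-tetramethoxyphenyl)(dimethylamino)methanolate (racemic, transient) | [Li+].[O-]C(N(C)C)c1c(OC)c(OC)c(Br)c(OC)c1OC | intermediate (not isolated)
5 | 4-bromo-2,3,5,6-tetramethoxybenzaldehyde | COc1c(OC)c(Br)c(OC)c(OC)c1C=O | intermediate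
6 | 1-bromo-2,3,5,6-tetramethoxy-4-(2-methoxyethenyl)benzene (E/Z mixture) | COC=Cc1c(OC)c(OC)c(Br)c(OC)c1OC | intermediate
7 | 6-bromo-1H-indole | Brc1ccc2cc[nH]c2c1 | starting material
8 | sodium 6-bromoindol-1-ide | [Na+].Brc1ccc2cc[n-]c2c1 | intermediate (not isolated)
9 | 6-bromo-1-(triisopropylsilyl)-1H-indole | CC(C)[Si](C(C)C)(C(C)C)n1ccc2ccc(Br)cc21 | intermediate
10 | [1-(triisopropylsilyl)-1H-indol-6-yl]lithium | [Li]c1ccc2ccn([Si](C(C)C)(C(C)C)C(C)C)c2c1 | intermediate (not isolated)
11 | 6-(3-methylbut-2-en-1-yl)-1-(triisopropylsilyl)-1H-indole | CC(C)=CCc1ccc2ccn([Si](C(C)C)(C(C)C)C(C)C)c2c1 | intermediate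
12 | 6-(3-methylbut-2-en-1-yl)-3-(4,4,5,5-tetramethyl-1,3,2-dioxaborolan-2-yl)-1-(triisopropylsilyl)-1H-indole | CC(C)=CCc1ccc2c(B3OC(C)(C)C(C)(C)O3)cn([Si](C(C)C)(C(C)C)C(C)C)c2c1 | intermediate
13 | 3-[2,3,5,6-tetramethoxy-4-(2-methoxyethenyl)phenyl]-6-(3-methylbut-2-en-1-yl)-1-(triisopropylsilyl)-1H-indole (E/Z mixture) | COC=Cc1c(OC)c(OC)c(-c2cn([Si](C(C)C)(C(C)C)C(C)C)c3cc(CC=C(C)C)ccc23)c(OC)c1OC | intermediate
14 | 3-[2,3,5,6-tetramethoxy-4-(2-methoxyethenyl)phenyl]-6-(3-methylbut-2-en-1-yl)-1H-indole (E/Z mixture) | COC=Cc1c(OC)c(OC)c(-c2c[nH]c3cc(CC=C(C)C)ccc23)c(OC)c1OC | intermediate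
15 | 2-{2,3,5,6-tetramethoxy-4-[6-(3-methylbut-2-en-1-yl)-1H-indol-3-yl]phenyl}acetaldehyde | O=CCc1c(OC)c(OC)c(-c2c[nH]c3cc(CC=C(C)C)ccc23)c(OC)c1OC | intermediate (key-step precursor)
16 | 4-(allyloxy)aniline | Nc1ccc(OCC=C)cc1 | starting material
17 | 4-(allyloxy)benzenediazonium chloride | C=CCOc1ccc([N+]#N)cc1.[Cl-] | intermediate (not isolated)
18 | [4-(allyloxy)phenyl]hydrazine hydrochloride | Cl.NNc1ccc(OCC=C)cc1 | intermediate (not isolated)
19 | [4-(allyloxy)phenyl]hydrazine | NNc1ccc(OCC=C)cc1 | intermediate (key-step precursor)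
20 | 4-(allyloxy)phenylhydrazone of aldehyde 15 | C=CCOc1ccc(NN=CCc2c(OC)c(OC)c(-c3c[nH]c4cc(CC=C(C)C)ccc34)c(OC)c2OC)cc1 | intermediate (not isolated)
21 | 5-(allyloxy)-3-{2,3,5,6-tetramethoxy-4-[6-(3-methylbut-2-en-1-yl)-1H-indol-3-yl]phenyl}-1H-indole | C=CCOc1ccc2[nH]cc(-c3c(OC)c(OC)c(-c4c[nH]c5cc(CC=C(C)C)ccc45)c(OC)c3OC)c2c1 | intermediate (key-step product)
22 | 3-{2,3,5,6-tetramethoxy-4-[6-(3-methylbut-2-en-1-yl)-1H-indol-3-yl]phenyl}-1H-indol-5-ol | COc1c(OC)c(-c2c[nH]c3ccc(O)cc23)c(OC)c(OC)c1-c1c[nH]c2cc(CC=C(C)C)ccc12 | target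

**Total step count:** 12.
**Longest linear sequence:** 8 steps (1, 2, 3, 7, 8, 9, 11, 12). The indole branch 4, 5, 6, 7, 8, 9, 11, 12 is of equal length.

**Steps most likely to fail**

Step 11.
- What may go wrong: heterolytic N–N cleavage of the protonated ene-hydrazine may outrun the sigmatropic shift. Tautomerisation next to the crowded central ring may be slow. The free C2 position of the resident indole may add to the activated hydrazone carbon.
- Fallback: it sets out from 15 and comes back at 22. It makes the same two bonds by palladium catalysis instead of acid.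
- Commercial 4-[(tert-butyldimethylsilyl)oxy]aniline is iodinated ortho to nitrogen with NIS to give 4-[(tert-butyldimethylsilyl)oxy]-2-iodoaniline F1.
- Heating 15 with F1, Pd(OAc)2 and DABCO in DMF at 85 °C should condense amine and aldehyde (N1–C2). An intramolecular Heck-type cyclisation of the arylpalladium species onto the enamine carbon then closes C3–C3a and gives the 5-(tert-butyldimethylsilyloxy)indole analogue of 21 F2.
- A silyl ether replaces the allyl ether here because zerovalent palladium would ionise the latter. TBAF buffered with AcOH then releases 22.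

Step 7.
- What may go wrong: protodeboronation of the indol-3-ylboronate may outpace slow oxidative addition and transmetalation at the electron-rich carbon flanked by two methoxy groups.
- Fallback: it sets out from 11 and 6 and comes back at 13. It reverses the polarity of the partners and changes the metal.
- Compound 11 is brominated at C3 with NBS in THF at −78 °C, where the silylindole reacts far faster than the prenyl alkene. This gives 3-bromo-6-(3-methylbut-2-en-1-yl)-1-(triisopropylsilyl)-1H-indole F3.
- Compound 6 undergoes Br–Li exchange with n-BuLi at −78 °C to give [2,3,5,6-tetramethoxy-4-(2-methoxyethenyl)phenyl]lithium F4. ZnCl2 converts this into the corresponding arylzinc chloride F5.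
- Negishi coupling of F5 with F3 (Pd2(dba)3, RuPhos, THF, 60 °C) should give 13 in a water-free medium, where protodemetalation has no proton source.

Step 9.
- What may go wrong: the liberated arylacetaldehyde may condense under acid with the nucleophilic indole of a second molecule, undergo aldol oligomerisation or air oxidation, or the prenyl alkene may hydrate on long exposure.
- Fallback: it sets out from 2 (with 12) and comes back at 15. It reaches the aldehyde by oxidation under non-acidic conditions.
- Aryllithium 3, made from 2 as in step 2, is trapped with ethylene oxide to give 2-(4-bromo-2,3,5,6-tetramethoxyphenyl)ethanol F6.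
- Suzuki–Miyaura coupling of F6 with 12 under the step 7 conditions gives the N-silylated indolyl arylethanol F7. TBAF removes the silyl group to give 2-{2,3,5,6-tetramethoxy-4-[6-(3-methylbut-2-en-1-yl)-1H-indol-3-yl]phenyl}ethanol F8.
- Parikh–Doering oxidation (SO3·pyridine, DMSO, Et3N, 0 °C) should then deliver 15.

**Further compounds**
F1 | step 11 | 4-[(tert-butyldimethylsilyl)oxy]-2-iodoaniline | Nc1ccc(O[Si](C)(C)C(C)(C)C)cc1I
F2 | step 11 | 5-[(tert-butyldimethylsilyl)oxy]-3-{2,3,5,6-tetramethoxy-4-[6-(3-methylbut-2-en-1-yl)-1H-indol-3-yl]phenyl}-1H-indole | CC(C)(C)[Si](C)(C)Oc1ccc2[nH]cc(-c3c(OC)c(OC)c(-c4c[nH]c5cc(CC=C(C)C)ccc45)c(OC)c3OC)c2c1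
F3 | step 7 | 3-bromo-6-(3-methylbut-2-en-1-yl)-1-(triisopropylsilyl)-1H-indole | CC(C)=CCc1ccc2c(Br)cn([Si](C(C)C)(C(C)C)C(C)C)c2c1
F4 | step 7 | [2,3,5,6-tetramethoxy-4-(2-methoxyethenyl)phenyl]lithium | COC=Cc1c(OC)c(OC)c([Li])c(OC)c1OC
F5 | step 7 | [2,3,5,6-tetramethoxy-4-(2-methoxyethenyl)phenyl]zinc chloride | COC=Cc1c(OC)c(OC)c([Zn]Cl)c(OC)c1OC
F6 | step 9 | 2-(4-bromo-2,3,5,6-tetramethoxyphenyl)ethanol | OCCc1c(OC)c(OC)c(Br)c(OC)c1OC
F7 | step 9 | 2-{2,3,5,6-tetramethoxy-4-[6-(3-methylbut-2-en-1-yl)-1-(triisopropylsilyl)-1H-indol-3-yl]phenyl}ethanol | OCCc1c(OC)c(OC)c(-c2cn([Si](C(C)C)(C(C)C)C(C)C)c3cc(CC=C(C)C)ccc23)c(OC)c1OC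
F8 | step 9 | 2-{2,3,5,6-tetramethoxy-4-[6-(3-methylbut-2-en-1-yl)-1H-indol-3-yl]phenyl}ethanol | OCCc1c(OC)c(OC)c(-c2c[nH]c3cc(CC=C(C)C)ccc23)c(OC)c1OC
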